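The readings were generated by integration for substances that don't exist; the scatter is artificial.

| flask | starting material | coupling partner | free catalyst | second catalyst | remark | time |
|---|---|---|---|---|---|---|
| Friday's | 20 mM | 9 mM | 0.20 mM | 3 mM | run made earlier |  |
| Tuesday's | 20 mM | 14 mM | 0.20 mM | 3 mM | run made earlier |  |
| Saturday's | 20 mM | 18 mM | 0.20 mM | 4.5 mM | run made earlier |  |
| flask | 20 mM | 18.0 mM | 0.20 mM | 3.0 mM |  | 20 h |

| run | time / h | open intermediate / % | target / % |
|---|---|---|---|
| Friday's | 0.200 | 51.9 | 4.4 |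
| Friday's | 0.417 | 68.9 | 12.3 |
| Friday's | 1.00 | 68.9 | 26.0 |
| Friday's | 2.00 | 60.1 | 33.2 |
| Friday's | 4.00 | 55.6 | 33.8 |
| Friday's | 10.0 | 54.0 | 31.1 |
| Friday's | 20.0 | 54.3 | 28.4 |
| Tuesday's | 0.200 | 50.4 | 5.5 |
| Tuesday's | 0.417 | 63.2 | 16.8 |
| Tuesday's | 1.00 | 56.6 | 36.7 |
| Tuesday's | 2.00 | 43.9 | 47.6 |
| Tuesday's | 4.00 | 35.6 | 50.3 |
| Tuesday's | 10.0 | 32.2 | 50.3 |
| Tuesday's | 20.0 | 32.6 | 48.7 |
| Saturday's | 0.200 | 45.2 | 10.8 |
| Saturday's | 0.667 | 46.5 | 40.5 |
| Saturday's | 2.00 | 25.3 | 59.5 |
| Saturday's | 6.00 | 17.3 | 58.6 |
| Saturday's | 20.0 | 15.2 | 57.3 |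

(standard deviation of a reading: 0.5 percentage points)

1. time up to 20 h at which open intermediate stands highest
2. the amount of open intermediate, in percent of the starting material charged, at that time



- Tuesday's run, with coupling partner at 0.700 of the starting material, shows three rungs of time; the flask has 0.900.
- Top rung: filling. Taking what is missing from open intermediate plus target as starting material left, Tuesday's reading at 0.200 h gives a fill constant of 4.09 h⁻¹. Saturday's gives 4.10 h⁻¹, with more partner and more second catalyst than Tuesday's.
- Next rung: draining. Tuesday's target gain from 0.200 h to 0.417 h, per open intermediate and per equivalent of partner left, reads 1.56 h⁻¹. Friday's window reads 1.64 h⁻¹.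
- With the partner used as in Tuesday's window, the flask gets a pseudo-first-order drain constant of 1.23 h⁻¹, slower than the fill.
- Last rung: stalling. Tuesday's target reads 50.3% at 4.00 h and 50.3% at 10.0 h, a stall later than the flask's reckoned drain time of 0.813 h.
- The split ratio, fill constant over drain constant, is 3.33 for the flask.
- For two first-order steps in series, a split of 1 is the zero of the scale: the peak is 36.8% of the charge. Any split s above it gives a peak of s^(-1/(s-1)) at ln(s) over the difference of the constants.
- The flask is thus reckoned at 59.7% and 0.420 h.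
- The forecast says 59% (56.5% to 61.5%) at 0.45 h (0.37 h to 0.55 h): “The peak occurs where formation equals consumption.” The reckoning here stands higher and earlier.
- The flask peaks at 0.447 h with 59.1%, inside the forecast's ranges.

    starting material + free catalyst → free catalyst + open intermediate (k = 350 L mol⁻¹ min⁻¹)
    second catalyst + open intermediate ⇌ catalyst intermediate (K = 3.50 L mol⁻¹, k = 180 L mol⁻¹ min⁻¹)
    coupling partner + catalyst intermediate → second catalyst + target (k = 140 L mol⁻¹ min⁻¹)
    second catalyst + target → spent catalyst (k = 0.530 L mol⁻¹ min⁻¹)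
    starting material + target → side product (k = 0.770 L mol⁻¹ min⁻¹)

- At that peak the flask holds 59.1% open intermediate against 14.7% starting material, a ratio of 4.02, above the reckoned split.

- The neighbour flask charges 1.2 mM of second catalyst, 0.400 of this flask's. Scaling the drain by that share gives a split of 8.33 and a reckoned peak of 74.9%. That neighbour flask peaks at 73.8%.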